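The data come from a simulation on assumed constants; the scatter is artificial.

At the reading time of 2.5 h, green beats red if it has come far enough towards its own equilibrium at 70 °C, so I counted that distance in powers of ten.

| setting | west | south | red | green |
|---|---|---|---|---|
| Q | 0.12 M | 0.083 M | 0.083 M | 0.083 M |
| D | 0.083 M | 0.083 M | 0.0830 M | 0.300 M |
| X | 0.0415 M | 0.021 M | 0.0415 M | 0.0415 M |
| temperature | 100 °C | 100 °C |  |  |
| remark | run made earlier | run made earlier | at 100 °C until 80 min, from then on at 70 °C | at 70 °C throughout |
| time |  |  | 2.5 h | 2.5 h |

| run | time / min | L / % | Q / % |
|---|---|---|---|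
| west | 8.00 | 6.5 | 93.3 |
| west | 15.0 | 10.5 | 89.8 |
| west | 25.0 | 14.6 | 85.7 |
| west | 30.0 | 15.9 | 84.5 |
| west | 40.0 | 17.1 | 81.8 |
| west | 50.0 | 17.6 | 82.1 |
| south | 8.00 | 6.2 | 92.5 |
| south | 15.0 | 11.7 | 88.0 |
| south | 25.0 | 16.5 | 83.2 |
| south | 30.0 | 17.7 | 81.4 |
| south | 40.0 | 19.7 | 79.5 |
| south | 50.0 | 22.1 | 76.8 |

(readings scatter by 0.3 percentage points)

- what was read earlier has a scatter of 0.3 percentage points, one standard deviation
- the earlier runs do not show what temperature does; that part of a forecast is a guess
- no earlier run changes the charge of D; that part of a forecast is a guess

- which one finishes higher in amount of L, in percent of the Q charged ("neither" within 2 percentage points) (red / green / neither)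
- amount of L at the end, in percent of the Q charged, red
- amount of L at the end, in percent of the Q charged, green

West's L rose by 0.5 percentage points between its last two readings, and I took the last reading as equilibrium: K = cL cX/(cQ cD) read there was 0.217. Applied to the charges, and kept unchanged at 70 °C as a guess, this K gave equilibrium shares of L of 19.9% for red and 42.7% for green.

West's first reading showed its gap to equilibrium closing at 0.0576 /min. I scaled that rate with cD over the equilibrium share, first order in D being another guess. At 100 °C this put green at 5.59 powers of ten by the reading. Slowed 10-fold, the forecast's guess, which I borrowed, that estimate became m = 0.559. This m is the decades of approach, the powers of ten by which the gap to equilibrium has shrunk at the reading. It left 0.276 of green's gap, so I expected 30.9%.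

My estimate gave red 1.77 decades at 100 °C before cooling, more than green's, so I put red at its equilibrium share: in this reckoning, thermodynamic control in red against kinetic control in green. On these equilibrium shares, for red to tie or win, green must stop within 2 points of red, which needs m below 0.312, a slowing of 1.25 powers of ten where I assumed one.

The forecast said green, with 20% for red and 28% for green, lower than my green; it warned: “The D order and activation energy are guesses, so this is uncertain.”

    Q + D ⇌ X + L (K = 0.370, k = 7.10 /M/h, Ea = 87.0 kJ/mol, ΔH = 4.00 kJ/mol)
    L + D ⇌ X + E (K = 0.360, k = 1.30 /M/h, Ea = 88.0 kJ/mol, ΔH = −66.0 kJ/mol)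
    D → J (k = 0.340 /h, Ea = 106 kJ/mol)
    (constants at 100 °C)

Red gave 19.4% and green 29.3%, so green finished higher. Set against the equilibrium share I reckoned, green's result reads back as m = 0.503, above the critical 0.312. In this reckoning m grows in step with time, so green read at 1.0 h should stand at m = 0.201, with L at 15.8%. That reading of green gave 15.3%.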